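## Analysis of the target

The target joins a cis-fused perhydroazulene to a 2,7-dioxabicyclo[3.2.1]octan-3-one. The carbocycle carries an exocyclic methylene next to one ring-fusion carbon, a gem-dimethyl carbon next to the other, and a methyl-bearing quaternary carbon in the five-membered ring. The heterobicycle is numbered C1 (acetal CH), O2, C3 (lactone C=O), C4, C5 (bridgehead CH), C6, O7, C8 (one-atom bridge). C4 bears an equatorial acetoxy group (cis to the C6–O7 bridge), C6 an exo methoxycarbonyl group, and C8 the hydroazulenyl group, syn to the lactone bridge. These five contiguous stereocentres adjoin the three of the carbocycle: two cis ring-fusion CH groups and the quaternary carbon, whose side chain lies on the face of the ring-fusion hydrogens. The sensitive groups are the acyloxy acetal at C1 (cleaved by base and nucleophiles, scrambled by acid), the 1,1-disubstituted alkene (migrates in strong acid), the acetate next to the lactone carbonyl and the epimerisable α-alkoxy ester. The synthesis is hard for three reasons: the bond from the quaternary carbon to C8 joins two congested centres, configuration must be relayed from one half to the other, and the hydroxy acid aldehyde behind the heterobicycle can also close to a γ-lactone or a fused lactol. The strategy rests on the six-membered lactone ring O2–C3–C4–C5–C8–C1. It is read as an enal (C1 the formyl carbon, C8 the α-carbon, C5 the β-carbon) joined to a glycolate ketene acetal (C3, C4) across the C4–C5 and O2–C3 bonds, with C6 as the allylic stereocentre that steers the addition.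

## Retrosynthetic reasoning

**C6 arm and C4 ester.** The methyl ester of target 33 is traced through acid 32 and primary alcohol 31 to the PMB ether 30, and the acetate of 30 to the silyl ether 28. Both are kept for the end because the α-alkoxy ester is epimerisable and because C4–O must stay blocked while the acetal lactone is closed.

**C1–O2 bond.** Cutting the acyloxy acetal of 28 gives lactol acid 27. The forward step is capture of a furanosyl cation by the carboxylic acid. It is done with C4–O silylated, since a free C4 hydroxyl would allow the lactol to re-form on that oxygen and the C6 oxygen to lactonise, giving the fused γ-lactone lactol.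

**Hydrolysis level.** Lactol acid 27 is the hydrolysis product of the cycloadduct 26. Its silyl orthoester is the carboxyl group, its enol ether the aldehyde, and its triethylsilyl ether the lactol oxygen.

**C4–C5 and O2–C3 bonds (key disconnection).** The dihydropyran 26 is cut into the enal 22 and the ketene acetal 25. This is the place to cut because one step then makes the lactone C–C bond, brings in the C4 oxygen and sets C4 and C5 under control of the stereocentre that becomes C6. The forward reaction has to be a face-selective, exo-selective [4+2] addition to a hindered oxadiene without attack at the formyl carbon.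

**C5=C8 bond of the enal.** Enal 22 is cut at its double bond into aldehyde 14 and the glyceraldehyde 19, joined through the silyl enol ether 20 and the aldol 21. Dehydration is expected to place the β-substituent trans to the tertiary group, which is the geometry drawn for 22. The α-carbon becomes trigonal ring carbon C5 of 26.

**Chiral pool for C6.** Aldehyde 19 comes from (S)-solketal 15 through 16, 17 and 18. The free hydroxymethyl group becomes the PMB ether and the ring CH2O becomes the formyl group, which gives the (S)-aldehyde needed.

**Ketene acetal.** 25 is reached from glycolic acid 23 through 24. The all-tert-butyldimethylsilyl form is chosen so that C4–O survives the hydrolysis that frees the lactol, and so that the orthoester carbon of 26 is not stereogenic.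

**Side chain and methylene of 14.** Aldehyde 14 is traced through 13 and 12 to the allyl ketone 10. The ketone is the precursor of the exocyclic methylene, and the allyl group supplies the acetaldehyde arm by cleavage while no other alkene is present.

**Seven-membered ring.** Ketone 10 is the one-carbon ring expansion product of hydrindanone 8, with migration of the unhindered methylene.

**Quaternary carbon.** Hydrindanone 8 arises by conjugate allylation of enone 7. This forms the bond from the quaternary carbon to its side chain and, on protonation, the second ring-fusion centre.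

**Cyclopentene annulation.** Enone 7 is opened by retro-aldol to the diketone 6 and so to ketal 5. Ketal 5 is the conjugate adduct of 4,4-dimethylcyclohex-2-en-1-one 1 and the zinc reagent made from bromide 2. The catalyst in this addition sets the first stereocentre of the carbocycle.

## Alternatives that were turned down

**Alternative 1:** This disconnects two C–C bonds of the seven-membered ring. The forward step is decomposition of the cyclopentenyl diazoacetate A2 with Rh2(S-DOSP)4, cyclopropanation of the unsubstituted double bond of 4-methylpenta-1,3-diene A3, and Cope rearrangement of the divinylcyclopropane to the cycloheptadiene ester A1.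
- For it: the seven-membered ring, the gem-dimethyl carbon and one ring-fusion centre are made in one catalytic, convergent step, with the quaternary carbon and its acetate arm already in place. On economy of the carbocycle it is stronger than the sequence 1 → 14 used here, which depends on substrate control in the allylation.
- Against it: A1 still needs reduction of a tetrasubstituted enoate alkene to set the second ring-fusion CH cis, conversion of the ester carbon into the methylene carbon, and an enantioselective synthesis of the quaternary centre of A2. None of the five stereocentres of the heterobicycle is addressed.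
- In exchange, the chosen strategy offers one step that builds the lactone ring and two of those centres from a chiral-pool stereocentre.

**Alternative 2:** This disconnects the bond between the quaternary carbon and a ring carbonyl carbon. The forward step treats the bicyclo[5.4.0] epoxy ketone A5 with BF3·OEt2; the epoxide opens at the methyl-bearing carbon and the acyl carbon shifts to it, contracting the ring to the diketo aldehyde A4.
- For it: the quaternary stereocentre is formed stereospecifically (migration with inversion), and the cis ring fusion is already in place. On the configuration of the quaternary carbon it is stronger than conjugate allylation of 7.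
- Against it: the formyl group of A4 is one carbon short of the acetaldehyde arm of 14, an extra cyclopentanone carbonyl has to be deleted, three carbonyl groups must be told apart, and A5 needs a stereodefined 6-7 bicycle and a face-selective epoxidation.
- The chosen strategy reaches 14 in seven steps and places its main risk in the step that builds most of the heterobicycle.

**Alternative 3:** This disconnects the C5–C8 bond. The forward step treats bromoacetal A7 with Bu3SnH and AIBN; the C8 radical adds 5-exo to the tert-butyl enoate and closes the tetrahydrofuran A6.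
- For it: the Ueno–Stork cyclisation is neutral and dependable, and the acetal carbon is carried as a methyl acetal before any lactone exists. On the closure of the tetrahydrofuran acetal it is stronger than the lactol chemistry of step 18.
- Against it: A6 has no oxygen at C4, so a late, stereoselective α-hydroxylation of the lactone would be needed. A7 is a bromoacetal next to the quaternary carbon and hard to assemble. A secondary radical flanked by that carbon gives uncertain C5/C8 control, and tin must be removed.
- The chosen strategy brings in the C4 oxygen together with the C4–C5 bond and uses one allylic stereocentre for both new centres.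

Key step: step 17

## Remarks on the chemistry

- "Hydroazulenyl" means the cis-fused 3,8,8-trimethyl-4-methylenedecahydroazulen-3-yl group of 14 (H-3a and H-8a cis, the bond from C-3 on their face).
- The heterobicycle is numbered as in the analysis. The dihydropyran 26 is numbered O1, C2 (orthoester), C3, C4, C5, C6.
- Assumption: dehydration of 21 gives the (2Z)-enal (β-substituent trans to the tertiary group).
- Assumption: the (S,R,R)-phosphoramidite is the ligand enantiomer that gives (3R)-5, by analogy with its sense on cyclohex-2-enone. Its antipode would be used if the sense proved opposite.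

## Route

Step 1
Reactants: 1 4,4-dimethylcyclohex-2-en-1-one; 2 2-(2-bromoethyl)-2-methyl-1,3-dioxolane
Product: 5 (3R)-4,4-dimethyl-3-[2-(2-methyl-1,3-dioxolan-2-yl)ethyl]cyclohexan-1-one, via Grignard reagent 3 (not isolated), via diorganozinc 4 (not isolated)
Conditions: 2, Mg, THF, 25 °C; ZnCl2 (0.5 equiv), then 1,4-dioxane, filtration; 1, Cu(OTf)2 (2 mol %), (S)-(1,1′-binaphthalene-2,2′-diyl) N,N-bis[(R)-1-phenylethyl]phosphoramidite (4 mol %), toluene, −30 °C
Reagents that add atoms: none
Why: Copper–phosphoramidite catalysed asymmetric conjugate addition of a functionalised dialkylzinc, a reaction for which 4,4-disubstituted cyclohexenones are standard substrates; the catalyst sets C-3, and the ketal-bearing chain is the one used for cyclopentene annulation.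

Step 2
Reactants: 5
Product: 7 (7aS)-3,7,7-trimethyl-1,2,5,6,7,7a-hexahydro-4H-inden-4-one, via diketone 6 (not isolated)
Conditions: 1 M HCl, THF, 23 °C; then KOH, MeOH, 65 °C
Reagents that add atoms: none
Why: Ketal hydrolysis followed by intramolecular aldol condensation; only the aldol between ring C-2 and the side-chain ketone can dehydrate (the bridged alternative would need a bridgehead alkene), and the stereocentre is not enolisable.

Step 3
Reactants: 7
Product: 8 cis-fused 3-allyl-3,7,7-trimethyloctahydro-4H-inden-4-one (allyl on the face of H-3a and H-7a)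
Conditions: allylSiMe3, TiCl4, CH2Cl2, −78 → −40 °C; aq. NaHCO3
Reagents that add atoms: allyltrimethylsilane, C=CC[Si](C)(C)C
Why: Hosomi–Sakurai conjugate allylation, the dependable way to a quaternary carbon at a fully substituted enone β-carbon; the allyl group should enter on the face of H-7a, away from the C-7 quaternary carbon, and protonation of the titanium enolate away from the axial C-7 methyl group should give the cis ring fusion.

Step 4
Reactants: 8
Product: 10 cis-fused 3-allyl-3,8,8-trimethyloctahydroazulen-4(1H)-one (allyl on the face of H-3a and H-8a), via α-silyl ketone 9 (not isolated)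
Conditions: TMSCHN2, BF3·OEt2, CH2Cl2, −78 → −30 °C; then 1 M HCl, THF, 23 °C
Reagents that add atoms: (trimethylsilyl)diazomethane, C[Si](C)(C)C=[N+]=[N-]
Why: Lewis acid-promoted diazoalkane homologation of a ketone; the unhindered CH2 should migrate in preference to the tertiary ring-fusion carbon, so the carbonyl stays next to C-3a, and mild acid removes the α-silyl group without touching the ring-fusion centre.

Step 5
Reactants: 10
Product: 12 cis-fused 3-(2,2-dimethoxyethyl)-3,8,8-trimethyloctahydroazulen-4(1H)-one, via keto aldehyde 11 (not isolated)
Conditions: O3, CH2Cl2/MeOH, −78 °C; Me2S; then p-TsOH (cat.), MeOH, 23 °C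
Reagents that add atoms: methanol, CO
Why: Ozonolysis of the only alkene present, then acetalisation of the unhindered aldehyde; the ketone, flanked by a tertiary carbon, should not ketalise.

Step 6
Reactants: 12
Product: 13 cis-fused 3-(2,2-dimethoxyethyl)-3,8,8-trimethyl-4-methylenedecahydroazulene
Conditions: Cp2TiMe2, toluene, 70 °C
Reagents that add atoms: dimethyltitanocene Cp2TiMe2, C[Ti](C)(C1C=CC=C1)C1C=CC=C1
Why: Petasis methylenation, which is non-basic and so should leave the epimerisable ring-fusion centre and the acetal alone while converting a hindered ketone.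

Step 7
Reactants: 13
Product: 14 2-(cis-fused 3,8,8-trimethyl-4-methylenedecahydroazulen-3-yl)acetaldehyde
Conditions: PPTS, acetone/H2O (9:1), 50 °C
Reagents that add atoms: water, O
Why: Mild acetal hydrolysis; pyridinium tosylate is too weak an acid to move the exocyclic double bond.

Step 8
Reactants: 15 (S)-solketal, (S)-(2,2-dimethyl-1,3-dioxolan-4-yl)methanol
Product: 16 (S)-4-[(4-methoxybenzyloxy)methyl]-2,2-dimethyl-1,3-dioxolane
Conditions: NaH, PMBCl, Bu4NI (cat.), THF/DMF, 0 → 23 °C
Reagents that add atoms: 4-methoxybenzyl chloride, COc1ccc(CCl)cc1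
Why: Williamson ether synthesis on the free primary alcohol; the stereocentre is not involved.

Step 9
Reactants: 16
Product: 17 (R)-3-(4-methoxybenzyloxy)propane-1,2-diol
Conditions: AcOH/H2O (4:1), 40 °C
Reagents that add atoms: none
Why: Acetonide hydrolysis under conditions that leave a PMB ether intact.

Step 10
Reactants: 17
Product: 18 (S)-1-(4-methoxybenzyloxy)-2,3-bis(triethylsilyloxy)propane
Conditions: TESCl, imidazole, DMF, 0 °C
Reagents that add atoms: chlorotriethylsilane, CC[Si](Cl)(CC)CC
Why: Exhaustive silylation of the diol.

Step 11
Reactants: 18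
Product: 19 (S)-3-(4-methoxybenzyloxy)-2-(triethylsilyloxy)propanal
Conditions: (COCl)2, DMSO, CH2Cl2, −78 → −30 °C; Et3N, −78 → 0 °C
Reagents that add atoms: none
Why: Swern conditions cleave and oxidise a primary triethylsilyl ether in the presence of a secondary one, so the aldehyde is obtained without a separate deprotection; the α-silyloxy aldehyde is used at once to avoid epimerisation.

Step 12
Reactants: 14
Product: 20 (E)-trimethylsilyl enol ether of 14, trimethyl[2-(hydroazulenyl)ethenyloxy]silane
Conditions: TMSOTf, Et3N, CH2Cl2, 0 °C
Reagents that add atoms: trimethylsilyl trifluoromethanesulfonate, C[Si](C)(C)OS(=O)(=O)C(F)(F)F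
Why: Soft enolisation of an aldehyde to its silyl enol ether; this defines which of the two enolisable aldehydes is the donor in the next step, and the geometry is of no consequence.

Step 13
Reactants: 20; 19
Product: 21 (4S)-2-(hydroazulenyl)-3-hydroxy-5-(4-methoxybenzyloxy)-4-(triethylsilyloxy)pentanal (mixture at C-2 and C-3)
Conditions: BF3·OEt2, CH2Cl2, −78 °C; aq. NaHCO3
Reagents that add atoms: none
Why: Mukaiyama aldol addition; the α-oxygenated aldehyde is the more electrophilic partner and is not enolised under Lewis acid at −78 °C, and both new centres are removed in the next step.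

Step 14
Reactants: 21
Product: 22 (2Z,4R)-2-(hydroazulenyl)-5-(4-methoxybenzyloxy)-4-(triethylsilyloxy)pent-2-enal
Conditions: MsCl, Et3N, CH2Cl2, −20 → 23 °C
Reagents that add atoms: none
Why: Mesylation and E1cB elimination; the β-substituent should settle trans to the tertiary hydroazulenyl group (cis to the formyl group), and triethylamine is too weak to deprotonate the γ-position, so C-4 keeps its configuration.

Step 15
Reactants: 23 glycolic acid
Product: 24 tert-butyldimethylsilyl 2-(tert-butyldimethylsilyloxy)acetate
Conditions: TBSCl, imidazole, DMF, 23 °C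
Reagents that add atoms: tert-butyldimethylsilyl chloride, CC(C)(C)[Si](C)(C)Cl
Why: Silylation of both the hydroxyl and the carboxyl group.

Step 16
Reactants: 24
Product: 25 1,1,2-tris(tert-butyldimethylsilyloxy)ethene
Conditions: LDA, THF, −78 °C; TBSCl, DMPU, −78 → 0 °C
Reagents that add atoms: tert-butyldimethylsilyl chloride, CC(C)(C)[Si](C)(C)Cl
Why: O-Silylation of the ester enolate to a ketene bis(silyl) acetal, the route by which glycolate ketene acetals are made; the two acetal oxygens carry the same group, so the reagent has no geometric isomers.

Step 17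
Reactants: 22; 25
Product: 26 (3,4-cis)-2,2,3-tris(tert-butyldimethylsilyloxy)-5-(hydroazulenyl)-4-[(1R)-2-(4-methoxybenzyloxy)-1-(triethylsilyloxy)ethyl]-3,4-dihydro-2H-pyran
Conditions: 25 (3 equiv), CH2Cl2, 1.2 GPa, 40 °C
Reagents that add atoms: none
Why: Inverse-electron-demand hetero-Diels–Alder reaction in which the s-cis enal is the electron-poor 4π component and the ketene acetal the electron-rich 2π component; polarity fixes the regiochemistry, the CH(OSi) carbon bonding to the enal β-carbon slightly ahead of the carbonyl oxygen bonding to the C(OSi)2 carbon. The closest known reaction type is the [4+2] addition of ketene acetals to 2-substituted enals to give 2,2-dioxy-3,4-dihydro-2H-pyrans; the tertiary α-substituent and the cis β-substituent are the untested features, and pressure is used in place of a Lewis acid, which would invite aldol addition to the formyl group. The dihydropyran is closed by the cycloaddition itself (bonds C3–C4 and O1–C2), suprafacially on both partners. C-4 is controlled by the allylic stereocentre: A(1,3) strain with the cis formyl group holds the allylic C–H in the plane of the oxadiene, and the nucleophilic ketene acetal should add anti to the C–OSiEt3 bond. C-3 follows from exo placement of the silyloxy group, away from the oxadiene and its α-substituent, which with the β-substituent on the inside position gives the 3,4-cis adduct. C-2 carries two identical silyloxy groups and C-5 stays trigonal, so no further isomers arise. The step therefore needs π-facial selectivity, exo selectivity and 1,4- over 1,2-addition; should ring closure lag behind C–C bond formation, the silyl-transfer isomer that results is hydrolysed to the same lactol acid 27 in step 18.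

Step 18
Reactants: 26
Product: 28 4-(tert-butyldimethylsilyloxy)-8-(hydroazulenyl)-6-[(4-methoxybenzyloxy)methyl]-2,7-dioxabicyclo[3.2.1]octan-3-one (4-OSi equatorial, 6-substituent exo, 8-substituent syn to the lactone bridge), via lactol acid 27 (not isolated)
Conditions: AcOH/THF/H2O (3:1:1), 23 °C; then CSA (0.2 equiv), 4 Å MS, CH2Cl2, 23 °C
Reagents that add atoms: none
Why: Aqueous acetic acid hydrolyses the silyl orthoester to the acid and the enol ether to the aldehyde and removes the triethylsilyl group, so the C-6 oxygen is locked at once in the lactol while the secondary TBS ether keeps C4–O out of play. Camphorsulfonic acid then ionises the lactol, and the carboxylic acid captures the furanosyl cation (acid-mediated acyloxy acetal formation, as used for dioxabicyclo[3.2.1]octanones). C-8 is set on protonation of the enol ether and stays exchangeable through the cation/enol ether pair, and the lactone should settle as the epimer that keeps the tertiary group away from the exo substituent on C-6.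

Step 19
Reactants: 28
Product: 30 4-acetoxy-8-(hydroazulenyl)-6-[(4-methoxybenzyloxy)methyl]-2,7-dioxabicyclo[3.2.1]octan-3-one, via hydroxy lactone 29 (not isolated)
Conditions: HF·pyridine, pyridine/THF, 0 → 23 °C; then Ac2O, DMAP, 23 °C
Reagents that add atoms: acetic anhydride, CC(=O)OC(C)=O
Why: Buffered fluoride removes the TBS ether without opening the acyloxy acetal, and acetylation in the same flask keeps the free α-hydroxy lactone from rearranging; the equatorial acetate is the configuration from step 17 and also the more stable one, since an axial group at C-4 would clash with the C-8 substituent.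

Step 20
Reactants: 30
Product: 31 4-acetoxy-8-(hydroazulenyl)-6-(hydroxymethyl)-2,7-dioxabicyclo[3.2.1]octan-3-one
Conditions: DDQ, CH2Cl2/pH 7 buffer, 0 °C
Reagents that add atoms: none
Why: Oxidative cleavage of the PMB ether under buffered conditions that spare the isolated alkene, the acetate and the acetal.

Step 21
Reactants: 31
Product: 32 4-acetoxy-8-(hydroazulenyl)-3-oxo-2,7-dioxabicyclo[3.2.1]octane-6-carboxylic acid
Conditions: TEMPO (cat.), PhI(OAc)2, MeCN/H2O, 23 °C
Reagents that add atoms: water, O
Why: Oxoammonium oxidation of a primary alcohol next to a ring oxygen to the acid, the method used for uronic acids; near-neutral conditions avoid epimerisation at C-6 in the aldehyde stage, and the exo position is in any case the favoured one.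

Step 22
Reactants: 32
Product: 33 methyl 4-acetoxy-8-(hydroazulenyl)-3-oxo-2,7-dioxabicyclo[3.2.1]octane-6-carboxylate (CNP0215240.1)
Conditions: TMSCHN2, PhMe/MeOH (4:1), 0 °C
Reagents that add atoms: (trimethylsilyl)diazomethane, C[Si](C)(C)C=[N+]=[N-]
Why: Esterification with a diazoalkane, free of acid and base, so the acyloxy acetal, the acetate and the α-alkoxy ester centre are untouched.

## Compound list

1 | 4,4-dimethylcyclohex-2-en-1-one | CC1(C)CCC(=O)C=C1 | starting material
2 | 2-(2-bromoethyl)-2-methyl-1,3-dioxolane | CC1(CCBr)OCCO1 | starting material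
3 | [2-(2-methyl-1,3-dioxolan-2-yl)ethyl]magnesium bromide | CC1(CC[Mg]Br)OCCO1 | intermediate
4 | bis[2-(2-methyl-1,3-dioxolan-2-yl)ethyl]zinc | CC1(CC[Zn]CCC2(C)OCCO2)OCCO1 | intermediate
5 | (3R)-4,4-dimethyl-3-[2-(2-methyl-1,3-dioxolan-2-yl)ethyl]cyclohexan-1-one | O=C1CCC(C)(C)[C@H](CCC2(C)OCCO2)C1 | intermediate
6 | (3R)-4,4-dimethyl-3-(3-oxobutyl)cyclohexan-1-one | O=C1CCC(C)(C)[C@H](CCC(C)=O)C1 | intermediate
7 | (7aS)-3,7,7-trimethyl-1,2,5,6,7,7a-hexahydro-4H-inden-4-one | O=C1CCC(C)(C)[C@@H]2CCC(C)=C12 | intermediate
8 | cis-fused 3-allyl-3,7,7-trimethyloctahydro-4H-inden-4-one (allyl on the face of H-3a and H-7a) | O=C1CCC(C)(C)[C@@H]2CC[C@@](C)(CC=C)[C@H]12 | intermediate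
9 | cis-fused 3-allyl-3,8,8-trimethyl-5-(trimethylsilyl)octahydroazulen-4(1H)-one (mixture at C-5) | O=C1C([Si](C)(C)C)CCC(C)(C)[C@@H]2CC[C@@](C)(CC=C)[C@H]12 | intermediate
10 | cis-fused 3-allyl-3,8,8-trimethyloctahydroazulen-4(1H)-one | O=C1CCCC(C)(C)[C@@H]2CC[C@@](C)(CC=C)[C@H]12 | intermediate
11 | 2-(cis-fused 3,8,8-trimethyl-4-oxodecahydroazulen-3-yl)acetaldehyde | O=C1CCCC(C)(C)[C@@H]2CC[C@@](C)(CC=O)[C@H]12 | intermediate
12 | cis-fused 3-(2,2-dimethoxyethyl)-3,8,8-trimethyloctahydroazulen-4(1H)-one | O=C1CCCC(C)(C)[C@@H]2CC[C@@](C)(CC(OC)OC)[C@H]12 | intermediate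
13 | cis-fused 3-(2,2-dimethoxyethyl)-3,8,8-trimethyl-4-methylenedecahydroazulene | C=C1CCCC(C)(C)[C@@H]2CC[C@@](C)(CC(OC)OC)[C@H]12 | intermediate
14 | 2-(cis-fused 3,8,8-trimethyl-4-methylenedecahydroazulen-3-yl)acetaldehyde | C=C1CCCC(C)(C)[C@@H]2CC[C@@](C)(CC=O)[C@H]12 | intermediate
15 | (S)-solketal, (S)-(2,2-dimethyl-1,3-dioxolan-4-yl)methanol | OC[C@H]1COC(C)(C)O1 | starting material
16 | (S)-4-[(4-methoxybenzyloxy)methyl]-2,2-dimethyl-1,3-dioxolane | COc1ccc(COC[C@H]2COC(C)(C)O2)cc1 | intermediate
17 | (R)-3-(4-methoxybenzyloxy)propane-1,2-diol | COc1ccc(COC[C@H](O)CO)cc1 | intermediate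
18 | (S)-1-(4-methoxybenzyloxy)-2,3-bis(triethylsilyloxy)propane | COc1ccc(COC[C@H](O[Si](CC)(CC)CC)CO[Si](CC)(CC)CC)cc1 | intermediate
19 | (S)-3-(4-methoxybenzyloxy)-2-(triethylsilyloxy)propanal | COc1ccc(COC[C@H](O[Si](CC)(CC)CC)C=O)cc1 | intermediate
20 | (E)-trimethyl[2-(hydroazulenyl)ethenyloxy]silane | C=C1CCCC(C)(C)[C@@H]2CC[C@@](C)(/C=C/O[Si](C)(C)C)[C@H]12 | intermediate
21 | (4S)-2-(hydroazulenyl)-3-hydroxy-5-(4-methoxybenzyloxy)-4-(triethylsilyloxy)pentanal (mixture at C-2 and C-3) | C=C1CCCC(C)(C)[C@@H]2CC[C@@](C)(C(C=O)C(O)[C@@H](O[Si](CC)(CC)CC)COCc3ccc(OC)cc3)[C@H]12 | intermediate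
22 | (2Z,4R)-2-(hydroazulenyl)-5-(4-methoxybenzyloxy)-4-(triethylsilyloxy)pent-2-enal | C=C1CCCC(C)(C)[C@@H]2CC[C@@](C)(/C(C=O)=C/[C@@H](O[Si](CC)(CC)CC)COCc3ccc(OC)cc3)[C@H]12 | intermediate
23 | glycolic acid | OCC(=O)O | starting material
24 | tert-butyldimethylsilyl 2-(tert-butyldimethylsilyloxy)acetate | CC(C)(C)[Si](C)(C)OCC(=O)O[Si](C)(C)C(C)(C)C | intermediate
25 | 1,1,2-tris(tert-butyldimethylsilyloxy)ethene | CC(C)(C)[Si](C)(C)OC=C(O[Si](C)(C)C(C)(C)C)O[Si](C)(C)C(C)(C)C | intermediate
26 | (3,4-cis)-2,2,3-tris(tert-butyldimethylsilyloxy)-5-(hydroazulenyl)-4-[(1R)-2-(4-methoxybenzyloxy)-1-(triethylsilyloxy)ethyl]-3,4-dihydro-2H-pyran | C=C1CCCC(C)(C)[C@@H]2CC[C@@](C)(C3=COC(O[Si](C)(C)C(C)(C)C)(O[Si](C)(C)C(C)(C)C)[C@@H](O[Si](C)(C)C(C)(C)C)[C@H]3[C@@H](O[Si](CC)(CC)CC)COCc4ccc(OC)cc4)[C@H]12 | intermediate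
27 | 2-(tert-butyldimethylsilyloxy)-2-[5-hydroxy-4-(hydroazulenyl)-2-(4-methoxybenzyloxymethyl)tetrahydrofuran-3-yl]acetic acid (anomers, C-4 of the ring not fixed) | C=C1CCCC(C)(C)[C@@H]2CC[C@@](C)(C3C(O)O[C@@H](COCc5ccc(OC)cc5)[C@@H]3[C@H](O[Si](C)(C)C(C)(C)C)C(=O)O)[C@H]12 | intermediate
28 | 4-(tert-butyldimethylsilyloxy)-8-(hydroazulenyl)-6-[(4-methoxybenzyloxy)methyl]-2,7-dioxabicyclo[3.2.1]octan-3-one | C=C1CCCC(C)(C)[C@@H]2CC[C@@](C)([C@@H]3[C@@H]4OC(=O)[C@@H](O[Si](C)(C)C(C)(C)C)[C@H]3[C@H](COCc5ccc(OC)cc5)O4)[C@H]12 | intermediate
29 | 4-hydroxy-8-(hydroazulenyl)-6-[(4-methoxybenzyloxy)methyl]-2,7-dioxabicyclo[3.2.1]octan-3-one | C=C1CCCC(C)(C)[C@@H]2CC[C@@](C)([C@@H]3[C@@H]4OC(=O)[C@@H](O)[C@H]3[C@H](COCc5ccc(OC)cc5)O4)[C@H]12 | intermediate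
30 | 4-acetoxy-8-(hydroazulenyl)-6-[(4-methoxybenzyloxy)methyl]-2,7-dioxabicyclo[3.2.1]octan-3-one | C=C1CCCC(C)(C)[C@@H]2CC[C@@](C)([C@@H]3[C@@H]4OC(=O)[C@@H](OC(C)=O)[C@H]3[C@H](COCc5ccc(OC)cc5)O4)[C@H]12 | intermediate
31 | 4-acetoxy-8-(hydroazulenyl)-6-(hydroxymethyl)-2,7-dioxabicyclo[3.2.1]octan-3-one | C=C1CCCC(C)(C)[C@@H]2CC[C@@](C)([C@@H]3[C@@H]4OC(=O)[C@@H](OC(C)=O)[C@H]3[C@H](CO)O4)[C@H]12 | intermediate
32 | 4-acetoxy-8-(hydroazulenyl)-3-oxo-2,7-dioxabicyclo[3.2.1]octane-6-carboxylic acid | C=C1CCCC(C)(C)[C@@H]2CC[C@@](C)([C@@H]3[C@@H]4OC(=O)[C@@H](OC(C)=O)[C@H]3[C@H](C(=O)O)O4)[C@H]12 | intermediate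
33 | methyl 4-acetoxy-8-(hydroazulenyl)-3-oxo-2,7-dioxabicyclo[3.2.1]octane-6-carboxylate, CNP0215240.1 | C=C1CCCC(C)(C)[C@@H]2CC[C@@](C)([C@@H]3[C@@H]4OC(=O)[C@@H](OC(C)=O)[C@H]3[C@H](C(=O)OC)O4)[C@H]12 | target

## Step count and least certain steps

Total: 22 steps. Longest linear sequence: 16 steps (steps 1–7, 12–14, 17–22).

**Step 17 (key step).** The addition may be unselective or may stall. Possible failures are poor π-facial discrimination at the β-carbon, attack at the formyl carbon, a high barrier because the β-substituent sits on the inside position of the oxadiene, or endo placement of the silyloxy group giving the C-3 epimer. The fallback sets out from 22 and 25 and replaces the cycloaddition by an open-chain Mukaiyama–Michael addition promoted by aluminium tris(2,6-diphenylphenoxide), Al(OC6H3Ph2)3, in toluene at −78 °C; its bulk shields the formyl carbon and enforces 1,4-addition. Aqueous work-up gives the aldehyde acid F1. The aqueous acetic acid of step 18 removes its triethylsilyl group and closes the lactol, so the fallback returns to the route at 27 and from there at 28.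

**Step 18.** Under acid the hydroxy acid aldehyde may drift into the γ-lactone by acylation of the C-6 oxygen after lactol opening, may lose the C-4 silyl ether and close the fused lactol, or may close with the C-8 epimer. The fallback sets out from 27 and closes the lactone by acylating the anomeric hydroxyl instead of trapping a cation: 2,4,6-trichlorobenzoyl chloride and Et3N give the mixed anhydride F2, and DMAP in toluene at high dilution closes it to 28. This is the mode of ring closure known for uronic acid 6,1-lactones and involves no oxocarbenium equilibration.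

**Step 3.** The allyl group may enter from the wrong face of the enone, or protonation may give the trans ring fusion, since the controlling centre is remote from the β-carbon. The fallback sets out from 7: allylmagnesium bromide adds 1,2 to give the tertiary allylic alcohol F3 (its epimer at the carbinol carbon is separated), and KH with 18-crown-6 in THF brings about an anionic oxy-Cope rearrangement. This delivers the allyl group suprafacially to C-3 and, after protonation, returns to the route at 8.

**Step 4.** The hindered ketone may fail to add the diazoalkane, or the ring-fusion carbon may migrate in part, placing the carbonyl one position off. The fallback sets out from 8 and is regiospecific. Kinetic enolisation (LDA, TMSCl) gives the silyl enol ether F4, Et2Zn/CH2I2 the siloxycyclopropane F5, and FeCl3 in DMF followed by NaOAc the cycloheptenone F6 (Saegusa-type ring expansion). Conjugate reduction with [(Ph3P)CuH]6 spares the allyl group and returns to the route at 10.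

**Step 13.** The neopentyl-type enol silane may add too slowly, and the Lewis acid may then strip the triethylsilyl ether or reverse the aldol. The fallback sets out from 14: tert-butylamine gives the imine F7, LDA at −78 °C metalates it, 19 is added, and buffered aqueous oxalic acid hydrolyses the adduct (directed aldol through a metalated imine). This returns to the route at 21.

## Further compounds

F1 | step 17 | 3-[(1R)-2-(4-methoxybenzyloxy)-1-(triethylsilyloxy)ethyl]-2-(tert-butyldimethylsilyloxy)-4-(hydroazulenyl)-5-oxopentanoic acid (mixture at C-4) | C=C1CCCC(C)(C)[C@@H]2CC[C@@](C)(C(C=O)[C@@H]([C@H](O[Si](C)(C)C(C)(C)C)C(=O)O)[C@@H](O[Si](CC)(CC)CC)COCc3ccc(OC)cc3)[C@H]12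
F2 | step 18 | mixed 2,4,6-trichlorobenzoic anhydride of 27 | C=C1CCCC(C)(C)[C@@H]2CC[C@@](C)(C3C(O)O[C@@H](COCc5ccc(OC)cc5)[C@@H]3[C@H](O[Si](C)(C)C(C)(C)C)C(=O)OC(=O)c6c(Cl)cc(Cl)cc6Cl)[C@H]12
F3 | step 3 | 4-allyl-3,7,7-trimethyl-1,2,5,6,7,7a-hexahydro-4H-inden-4-ol (allyl on the face of H-7a) | O[C@]1(CC=C)CCC(C)(C)[C@@H]2CCC(C)=C12
F4 | step 4 | cis-fused 3-allyl-3,7,7-trimethyl-4-(trimethylsilyloxy)-2,3,3a,6,7,7a-hexahydro-1H-indene | C[Si](C)(C)OC1=CCC(C)(C)[C@@H]2CC[C@@](C)(CC=C)[C@H]12
F5 | step 4 | siloxycyclopropane from F4 (cyclopropane fused across the former enol ether bond) | C[Si](C)(C)OC12CC1CC(C)(C)[C@@H]3CC[C@@](C)(CC=C)[C@H]23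
F6 | step 4 | cis-fused 3-allyl-3,8,8-trimethyl-2,3,3a,7,8,8a-hexahydroazulen-4(1H)-one | O=C1C=CCC(C)(C)[C@@H]2CC[C@@](C)(CC=C)[C@H]12
F7 | step 13 | N-tert-butyl imine of 14 | C=C1CCCC(C)(C)[C@@H]2CC[C@@](C)(C/C=N/C(C)(C)C)[C@H]12
A1 | alternative 1 | bicyclo[5.3.0]decadiene methyl ester with gem-dimethyl group and tert-butyl acetate arm | COC(=O)C1=C2[C@](C)(CC(=O)OC(C)(C)C)CC[C@H]2C(C)(C)C=CC1
A2 | alternative 1 | methyl 2-diazo-2-[5-(2-tert-butoxy-2-oxoethyl)-5-methylcyclopent-1-en-1-yl]acetate | COC(=O)C(=[N+]=[N-])C1=CCC[C@@]1(C)CC(=O)OC(C)(C)C
A3 | alternative 1 | 4-methylpenta-1,3-diene | C=CC=C(C)C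
A4 | alternative 2 | cis-hydroazulene diketone with quaternary formyl and methyl groups | O=C1CCCC(C)(C)[C@@H]2CC(=O)[C@@](C)(C=O)[C@H]12
A5 | alternative 2 | cis-fused bicyclo[5.4.0]undecane epoxy diketone | O=C1CCCC(C)(C)[C@@H]2CC(=O)[C@H]3O[C@@]3(C)[C@H]12
A6 | alternative 3 | 2-methoxytetrahydrofuran carrying hydroazulenyl, tert-butyl acetate arm and methyl ester | C=C1CCCC(C)(C)[C@@H]2CC[C@@](C)([C@@H]3C(OC)O[C@@H](C(=O)OC)[C@@H]3CC(=O)OC(C)(C)C)[C@H]12
A7 | alternative 3 | bromoacetal of the hydroazulenyl bromoacetaldehyde with a 4-hydroxypent-2-enedioate (tert-butyl enoate, methyl ester) | C=C1CCCC(C)(C)[C@@H]2CC[C@@](C)(C(Br)C(OC)O[C@@H](C(=O)OC)/C=C/C(=O)OC(C)(C)C)[C@H]12
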